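Readings and results stem from a simulated flask from invented constants.

The constant I carried from the earlier runs was a selectivity factor of 5.54, as read from the last blue readings; by this I mean the logarithm of the share of charged c(left-handed substrate) still present, divided by the same logarithm for c(right-handed substrate).

| flask | left-handed substrate | right-handed substrate | solid reagent | free catalyst | remark | time |
|---|---|---|---|---|---|---|
| grey | 20 mM | 20 mM | 0.75 equiv | 1.8 mol% | run made earlier |  |
| teal | 20 mM | 20 mM | 1.1 equiv | 1.8 mol% | run made earlier |  |
| blue | 40 mM | 40 mM | 1.5 equiv | 1.8 mol% | run made earlier |  |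
| flask | 20 mM | 20 mM | 1.50 equiv | 1.8 mol% |  | 30 min |

- grey (time / min: right-handed substrate / %, left-handed substrate / %): 1.33: 49.3, 47.0; 4.00: 48.5, 38.7; 6.00: 46.8, 35.3; 10.0: 46.0, 30.1; 15.0: 43.5, 27.6; 20.0: 44.9, 26.2; 25.0: 44.1, 24.2
- teal (time / min: right-handed substrate / %, left-handed substrate / %): 1.33: 49.5, 47.0; 4.00: 47.3, 38.7; 6.00: 45.2, 31.2; 10.0: 44.1, 24.8; 15.0: 41.7, 19.7; 20.0: 41.0, 18.0; 25.0: 39.9, 16.3
- blue (time / min: right-handed substrate / %, left-handed substrate / %): 2.00: 48.4, 44.3; 6.00: 45.2, 29.8; 12.0: 39.2, 15.8; 15.0: 37.3, 11.3; 25.0: 33.0, 5.0

(scatter of a reading: 0.5 percentage points)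

- free catalyst is single-handed; left-handed substrate and right-handed substrate are mirror images of each other, charged as a racemate, each of them at the stated concentration
- solid reagent is a solid; its amount is given per volume of the solution
- at the start none of the solid reagent is in solution

- whether the excess of right-handed substrate over left-handed substrate among what is left of the two reaches 98% by 30 min (no / yes)
- the highest excess of right-handed substrate over left-handed substrate among what is left of the two up to 30 min

My bench rule was to work in powers of ten: each power of ten lost by the right-handed substrate costs the left-handed substrate that factor in powers, so their ratio falls by 4.54 powers. An excess of 98% means a ratio of 0.0101, or 2.00 powers of ten, so the right-handed substrate had to fall by 0.439 powers, to 36.4% of its charge. Counted on the left-handed substrate, the two together then had to lose 1.63 equivalents. The runs had consumed 0.845 per solid reagent charged in grey by 25.0 min and 0.827 in blue by 25.0 min, so I assumed one solid reagent per substrate consumed. That is the rule's border, because the demand is 1.09 times the flask's charge of 1.50 equiv, so I expected the flask to miss 98%.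

The rule ties excess to conversion but not to time, so I bracketed the top. The teal run, at the flask's concentration but with less solid reagent, ended at 42.0%. The blue run, at the flask's equivalents but twice its concentration, ended at 73.7%, and I committed to the midpoint, 57.8%.

The forecast agreed with me in answering no but put the top higher than my midpoint, at 79%, within 70% to 88%, holding that “the flask should track the blue run”.

The flask gave no and a top of 60.4%.

    left-handed product ⇌ right-handed product (k = 2.00 × 10⁻⁵ s⁻¹)
    free catalyst + left-handed substrate ⇌ catalyst intermediate A (K = 26.0 M⁻¹, k = 140 M⁻¹ s⁻¹)
    solid reagent ⇌ partner, rate k3*(cs3 - [partner]) while solid is left; crystals form when [partner] > cs3 (solubility = 16.0 mM, k = 0.0130 s⁻¹)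
    2 free catalyst → spent catalyst (k = 3.00 M⁻¹ s⁻¹)
    free catalyst + right-handed substrate ⇌ catalyst intermediate B (K = 17.0 M⁻¹, k = 4.70 M⁻¹ s⁻¹)
    partner + catalyst intermediate B → free catalyst + right-handed product (k = 8.80 M⁻¹ s⁻¹)
    partner + catalyst intermediate A → free catalyst + left-handed product (k = 23.0 M⁻¹ s⁻¹)

At 30.0 min, spent catalyst stood at 66.6% of the catalyst charged, with partner still at 7.95 mM. The flask's own remnants, 18% of the left-handed substrate and 72% of the right-handed, gave the factor as 5.22. The neighbour charged with 3.80 equiv gave 5.46, yet its right-handed substrate stood at 68% of its charge, above the 36.4% required, and its top was 68.9%.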